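**Steady clearance.** One constant carries Tuesday's run, in which starting material and coupling partner make target: by 35 min it stands at 0.0482 min⁻¹. This is the clearance, the logarithm of starting material charged over starting material left, divided by time, an apparent pseudo-first-order constant. At 8.8 min the same run reads 0.0470 min⁻¹, so the semilogarithmic plot is close to straight. Saturday's run reads 0.0406 min⁻¹ at 8.8 min and 0.0383 min⁻¹ at 35 min.

| setting | Tuesday's | Thursday's | Saturday's | Monday's | Friday's |
|---|---|---|---|---|---|
| starting material | 0.150 M | 0.0600 M | 0.220 M | 0.150 M | 0.310 M |
| coupling partner | 0.450 M | 0.360 M | 0.450 M | 0.230 M | 0.450 M |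
| time |  |  |  |  | 35 min |

| run | time / min | [target] / M |
|---|---|---|
| Tuesday's run | 1.4 | 0.0095 |
| Tuesday's run | 2.2 | 0.0148 |
| Tuesday's run | 3.5 | 0.0225 |
| Tuesday's run | 5.6 | 0.0345 |
| Tuesday's run | 8.8 | 0.0508 |
| Tuesday's run | 14 | 0.0710 |
| Tuesday's run | 22 | 0.0976 |
| Tuesday's run | 35 | 0.1222 |
| Thursday's run | 1.4 | 0.0043 |
| Thursday's run | 2.2 | 0.0068 |
| Thursday's run | 3.5 | 0.0099 |
| Thursday's run | 5.6 | 0.0156 |
| Thursday's run | 8.8 | 0.0214 |
| Thursday's run | 14 | 0.0291 |
| Thursday's run | 22 | 0.0398 |
| Thursday's run | 35 | 0.0489 |
| Saturday's run | 1.4 | 0.0132 |
| Saturday's run | 2.2 | 0.0195 |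
| Saturday's run | 3.5 | 0.0297 |
| Saturday's run | 5.6 | 0.0457 |
| Saturday's run | 8.8 | 0.0661 |
| Saturday's run | 14 | 0.0951 |
| Saturday's run | 22 | 0.1263 |
| Saturday's run | 35 | 0.1625 |
| Monday's run | 1.4 | 0.0054 |
| Monday's run | 2.2 | 0.0073 |
| Monday's run | 3.5 | 0.0103 |
| Monday's run | 5.6 | 0.0145 |
| Monday's run | 8.8 | 0.0237 |
| Monday's run | 14 | 0.0354 |
| Monday's run | 22 | 0.0518 |
| Monday's run | 35 | 0.0701 |

(standard deviation of a reading: 0.001 M)

- Overall: starting material + coupling partner -> target.
- Constant volume, constant temperature.
- Bound and free are read together.
- "The second partner" is coupling partner.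
- An order is taken over about fifteen percent of the charge, up and down.

- apparent order in [starting material] of the starting rate, round the charge of the Tuesday's run (the rate where two percent of its starting material have turned into target) (one fixed amount of target, the same in the runs compared)
- apparent order in [coupling partner] of the starting rate, round the charge of the Tuesday's run (the rate where two percent of its starting material have turned into target)
- the Thursday's run starts with 0.0900 M less of starting material and of coupling partner than the Tuesday's run, and with no target. Compared where both hold the same amount of starting material, once fifteen percent of what the Thursday's run was charged with has turned into target, is the Thursday's run faster, slower or alike (within a tenth)?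
- target in the Friday's run at 35 min, as a share of the starting material charged

**Next charge.** The decision is whether Friday's charge of 0.310 M starting material makes more target in 35 min than Saturday's run did, or merely turns a smaller share. Tuesday's and Saturday's runs hold the same coupling partner, and Saturday's run, with the larger charge, has the lower clearance. At 35 min, the ratio of these two clearances equals the inverse ratio of the charges raised to the power 0.596; this is an end-of-run exponent from two runs, not a rate law. Extended from Saturday's run as a rough estimate, it gives Friday's run a clearance of 0.0313 min⁻¹, and frozen at that value, a share of 66.5%. That share is smaller than Saturday's, but the amount, 0.206 M, is more than Saturday's 0.1625 M. Friday's charge is worth running.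

**The forecast.** It gives orders of 0.72 and 1.15, the answer alike, and 66.5% for Friday's run, by “Integrating the saturation law for Friday, calibrated on Saturday”.

**The flask.** The simulation gives orders of 0.70 and 1.2, the answer alike, and 65.2% for Friday's run.

    starting material + 2 coupling partner → target + coupling partner (3.582 M⁻² min⁻¹)
    2 coupling partner ⇌ idle reagent dimer, settled at all times (5.860 M⁻¹)
    2 starting material ⇌ idle substrate dimer, settled at all times (5.230 M⁻¹)

**What holds.** Friday's result means a clearance of 0.0302 min⁻¹, against 0.0313 min⁻¹ carried forward, and 0.202 M of target, more than Saturday's 0.1625 M. Tuesday's clearance, used on Thursday's run with its equal excess of 0.300 M coupling partner, gives a half-time of 14.4 min, and the simulated one is 14.5 min. The binding of coupling partner into idle reagent dimer holds Friday's run at 65.2%: the simulated run without it reaches 97.3%, so this binding accounts for 92% of what is missing.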